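The benzene ring is cut at the bond between ring C1 (pentadecyl) and ring C2 (acetoxy). This exposes a linear tetraketide: the meta-disposed oxygens on C3 and C5 are former ketone oxygens, C1 is a former ketone carbon, and C2 once carried the terminal ester carbon. In one operation the key step folds methyl 3,5,7-trioxodocosanoate, a C22 chain with ketones at chain C3, C5 and C7 and a methyl ester at chain C1, into methyl 2,4-dihydroxy-6-pentadecylbenzoate by intramolecular aldol condensation and aromatisation, setting the complete ring substitution pattern. The ester carbon is afterwards exchanged for oxygen by a Dakin oxidation.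

Key step: step 3

Remark: the target has no stereocentre. Intermediate 6 is a transient mixture of stereoisomers and keto–enol tautomers and is written without configuration. "Ring C" numbers refer to the target (C1 pentadecyl, C2 acetoxy, C3 methoxy, C5 hydroxyl). "Chain C" numbers refer to open-chain ester 5 (chain C1 = ester carbon); chain C2 becomes ring C2 and chain C7 becomes ring C1. Commercial LiN(iPr)2 solution is assumed.

Step 1
Reactants: 1 triacetic acid lactone (4-hydroxy-6-methyl-2H-pyran-2-one)
Product: 2 methyl 3,5-dioxohexanoate
Conditions: Mg(OMe)2 (2 equiv), MeOH, reflux; then cold 1 M HCl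
Reagents that add atoms: methanol, CO, delivered as magnesium dimethoxide Mg(OMe)2, C[O-].C[O-].[Mg+2]
Why: Methoxide opens the pyranone at the lactone carbonyl, and the divalent-magnesium chelate of the resulting 3,5-diketo ester protects it from retro-Claisen cleavage and re-lactonisation (lactone methanolysis, a transesterification).

Step 2
Reactants: 2 methyl 3,5-dioxohexanoate; 3 methyl palmitate (methyl hexadecanoate)
Product: 5 methyl 3,5,7-trioxodocosanoate, via trilithium trienolate 4 (not isolated)
Conditions: 2 (2.2 equiv), LiN(iPr)2 (6.8 equiv), THF, 0 °C, 1 h; then 3 (1.0 equiv), 0 °C → rt; cold aq. HCl quench; crude 5 used at once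
Reagents that add atoms: none
Why: The trianion should react at its last-formed, most basic terminal carbanion (chain C6 of 2) in a Claisen-type C-acylation by the ester, and the twofold excess of trianion absorbs the proton transfer from the more acidic product.

Step 3
Reactants: 5 methyl 3,5,7-trioxodocosanoate
Product: 7 methyl 2,4-dihydroxy-6-pentadecylbenzoate, via cyclic aldol carbinol 6 (not isolated)
Conditions: K2CO3 (2 equiv), MeOH/THF 3:1, 0 °C → rt; then HCl in MeOH to pH 2, rt
Reagents that add atoms: none
Why: Carbonate in methanol ionises only the doubly activated methylenes, and the carbanion at chain C2 (between the ester and the C3 ketone) adds to the C7 ketone to give carbinol 6, which on acidification loses water and enolises at C3 and C5 to arene 7 (intramolecular aldol condensation with aromatisation). The closest known reaction type is the biomimetic cyclisation of 3,5,7-triketo esters to resorcylates. The single ring closes as a six-membered exo-trig aldol, 6-(enolendo)-exo-trig when the nucleophile is drawn as the C3 ketone enolate and enolexo when drawn as the ester enolate, both favoured modes, and the new bond is ring C1–C2. No lasting stereocentre is created, because the two centres of carbinol 6 are erased on aromatisation. The selectivity needed is C2-to-C7 aldol over C6-to-C1 Claisen closure (acylphloroglucinol), over lactonisation to a 4-hydroxy-2-pyranone and over the alternative C8-to-C3 aldol; it should be secured by the higher electrophilicity of the aliphatic C7 ketone compared with the enolate-conjugated ester, by the inability of carbonate to ionise the singly activated C8 methylene, and by a protic, weakly basic medium free of hydroxide and of chelating divalent magnesium, which would build polyanions or chelates in which the ester is the only non-enolised acceptor.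

Step 4
Reactants: 7 methyl 2,4-dihydroxy-6-pentadecylbenzoate
Product: 8 methyl 4-(benzyloxy)-2-hydroxy-6-pentadecylbenzoate
Conditions: BnBr (1.05 equiv), K2CO3 (1.2 equiv), acetone, rt → 45 °C
Reagents that add atoms: benzyl bromide, BrCc1ccccc1
Why: The C4 hydroxyl, para to the ester and not hydrogen-bonded, is the more acidic and more accessible phenol, so one equivalent of benzyl bromide should alkylate it selectively while the C2 hydroxyl stays chelated to the ester carbonyl (Williamson ether synthesis).

Step 5
Reactants: 8 methyl 4-(benzyloxy)-2-hydroxy-6-pentadecylbenzoate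
Product: 9 methyl 4-(benzyloxy)-2-methoxy-6-pentadecylbenzoate
Conditions: MeI (3 equiv), K2CO3 (2 equiv), DMF, 50 °C
Reagents that add atoms: iodomethane, CI
Why: With the para phenol capped, excess iodomethane and carbonate in a dipolar aprotic solvent should overcome the hydrogen bond and O-methylate the remaining phenol (Williamson ether synthesis).

Step 6
Reactants: 9 methyl 4-(benzyloxy)-2-methoxy-6-pentadecylbenzoate
Product: 10 [4-(benzyloxy)-2-methoxy-6-pentadecylphenyl]methanol
Conditions: LiAlH4 (1.5 equiv), THF, 0 °C → reflux; H2O/15% NaOH/H2O work-up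
Reagents that add atoms: none
Why: LiAlH4 is small enough to reduce the hindered, electron-rich benzoate to the benzyl alcohol, while the benzyl and methyl aryl ethers are inert (hydride reduction of an ester).

Step 7
Reactants: 10 [4-(benzyloxy)-2-methoxy-6-pentadecylphenyl]methanol
Product: 11 4-(benzyloxy)-2-methoxy-6-pentadecylbenzaldehyde
Conditions: activated MnO2 (10 equiv), CH2Cl2, rt
Reagents that add atoms: none
Why: Activated MnO2 oxidises benzylic alcohols selectively under neutral conditions, which avoids acid-induced self-alkylation of the electron-rich benzyl alcohol (heterogeneous benzylic oxidation).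

Step 8
Reactants: 11 4-(benzyloxy)-2-methoxy-6-pentadecylbenzaldehyde
Product: 13 4-(benzyloxy)-2-methoxy-6-pentadecylphenol, via aryl formate 12 (not isolated)
Conditions: mCPBA (1.3 equiv), CH2Cl2, 0 °C → rt; aq. Na2S2O3/NaHCO3 wash; then Et3N (cat.), MeOH, rt, under argon
Reagents that add atoms: 3-chloroperoxybenzoic acid (mCPBA), OOC(=O)c1cccc(Cl)c1
Why: In the peracid adduct the aryl group, made electron-rich by the ortho methoxy and para benzyloxy groups, should migrate in preference to hydride to give formate 12, which mild methanolysis cleaves to the phenol (Dakin-type Baeyer–Villiger oxidation).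

Step 9
Reactants: 13 4-(benzyloxy)-2-methoxy-6-pentadecylphenol
Product: 14 4-(benzyloxy)-2-methoxy-6-pentadecylphenyl acetate
Conditions: Ac2O (1.5 equiv), pyridine (3 equiv), DMAP (0.1 equiv), CH2Cl2, 0 °C → rt
Reagents that add atoms: acetic anhydride, CC(=O)OC(C)=O
Why: DMAP-catalysed acylation should acetylate even a 2,6-disubstituted phenol quickly, and it is the only free hydroxyl in 13 (nucleophile-catalysed esterification).

Step 10
Reactants: 14 4-(benzyloxy)-2-methoxy-6-pentadecylphenyl acetate
Product: 15 4-hydroxy-2-methoxy-6-pentadecylphenyl acetate (target)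
Conditions: H2 (1 atm), 10% Pd/C, EtOAc, rt
Reagents that add atoms: none
Why: Palladium on carbon under hydrogen cleaves the benzylic C–O bond, while the aryl acetate, the aryl methyl ether and the arene are untouched in neutral ethyl acetate (hydrogenolysis).

Compound list
1 | triacetic acid lactone (4-hydroxy-6-methyl-2H-pyran-2-one) | CC1=CC(O)=CC(=O)O1 | starting material
2 | methyl 3,5-dioxohexanoate | CC(=O)CC(=O)CC(=O)OC | intermediate
3 | methyl palmitate (methyl hexadecanoate) | CCCCCCCCCCCCCCCC(=O)OC | starting material
4 | trilithium trienolate (trianion) of methyl 3,5-dioxohexanoate | [Li+].[Li+].[Li+].C=C([O-])C=C([O-])C=C([O-])OC | intermediate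
5 | methyl 3,5,7-trioxodocosanoate | CCCCCCCCCCCCCCCC(=O)CC(=O)CC(=O)CC(=O)OC | intermediate
6 | methyl 2-hydroxy-4,6-dioxo-2-pentadecylcyclohexane-1-carboxylate (mixture of stereoisomers and tautomers) | CCCCCCCCCCCCCCCC1(O)CC(=O)CC(=O)C1C(=O)OC | intermediate
7 | methyl 2,4-dihydroxy-6-pentadecylbenzoate | CCCCCCCCCCCCCCCc1cc(O)cc(O)c1C(=O)OC | intermediate
8 | methyl 4-(benzyloxy)-2-hydroxy-6-pentadecylbenzoate | CCCCCCCCCCCCCCCc1cc(OCc2ccccc2)cc(O)c1C(=O)OC | intermediate
9 | methyl 4-(benzyloxy)-2-methoxy-6-pentadecylbenzoate | CCCCCCCCCCCCCCCc1cc(OCc2ccccc2)cc(OC)c1C(=O)OC | intermediate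
10 | [4-(benzyloxy)-2-methoxy-6-pentadecylphenyl]methanol | CCCCCCCCCCCCCCCc1cc(OCc2ccccc2)cc(OC)c1CO | intermediate
11 | 4-(benzyloxy)-2-methoxy-6-pentadecylbenzaldehyde | CCCCCCCCCCCCCCCc1cc(OCc2ccccc2)cc(OC)c1C=O | intermediate
12 | 4-(benzyloxy)-2-methoxy-6-pentadecylphenyl formate | CCCCCCCCCCCCCCCc1cc(OCc2ccccc2)cc(OC)c1OC=O | intermediate
13 | 4-(benzyloxy)-2-methoxy-6-pentadecylphenol | CCCCCCCCCCCCCCCc1cc(OCc2ccccc2)cc(OC)c1O | intermediate
14 | 4-(benzyloxy)-2-methoxy-6-pentadecylphenyl acetate | CCCCCCCCCCCCCCCc1cc(OCc2ccccc2)cc(OC)c1OC(C)=O | intermediate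
15 | 4-hydroxy-2-methoxy-6-pentadecylphenyl acetate | CCCCCCCCCCCCCCCc1cc(O)cc(OC)c1OC(C)=O | target

Total step count: 10
Longest linear sequence: 10 steps (1 → 15); methyl palmitate 3 enters at step 2.

Steps most likely to fail

Step 3 (key step). The ring may close through the wrong electrophile: the C6 carbanion may attack the ester carbon (Claisen closure), or an enol oxygen may acylate on it (lactonisation), instead of the C2-to-C7 aldol. The fallback masks the ester so that it cannot act as an acyl donor. It sets out from 3. Commercial 2,2,6-trimethyl-4H-1,3-dioxin-4-one would be deprotonated with LiN(SiMe3)2 (THF, −78 °C) and C-acetylated with acetyl chloride to 2,2-dimethyl-6-(2-oxopropyl)-4H-1,3-dioxin-4-one F1. Its dilithium dianion (LiN(iPr)2, THF, −78 °C, dianion in twofold excess) would be acylated at the terminal methyl by 3 to give 6-(2,4-dioxononadecyl)-2,2-dimethyl-4H-1,3-dioxin-4-one F2. Et3N in CH2Cl2 over 4 Å molecular sieves at rt should then effect the same C2–C7 aldol condensation and aromatisation to 7-hydroxy-2,2-dimethyl-5-pentadecyl-4H-1,3-benzodioxin-4-one F3, since the lactone acetal is inert to Claisen closure and to pyranone formation. NaOMe in MeOH would open F3 with loss of acetone, coming back to the route at 7.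

Step 2. Proton transfer from the more acidic triketo ester to the trianion, incomplete trianion formation, or attack of the amide base on the ester may drain the nucleophile and leave low conversion. The fallback reverses the order of bond formation, so that the carboxyl carbon rather than the fatty acyl group is introduced last. It sets out from 3. The dianion of commercial pentane-2,4-dione (NaH, then n-BuLi, THF, 0 °C, threefold excess) would be acylated at its terminal methyl by 3 to give henicosane-2,4,6-trione F4. Its trianion (LiN(iPr)2, 3 equiv, THF, 0 °C) would be carboxylated at the terminal methyl with excess CO2 to give 3,5,7-trioxodocosanoic acid F5, a reaction in which no acidic product competes for the nucleophile. Brief treatment with Me3SiCHN2 in toluene/MeOH at 0 °C would esterify the acid, coming back to the route at 5.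

Step 8. Hydride migration may compete with aryl migration in the peracid adduct (leading to the benzoic acid), or the peracid may oxidise the electron-rich ring. The fallback removes hydride as a competitor and installs the acetate directly. It sets out from 11. MeMgBr (THF, 0 °C) would give racemic 1-[4-(benzyloxy)-2-methoxy-6-pentadecylphenyl]ethan-1-ol F6, and MnO2 in CH2Cl2 would oxidise it to 1-[4-(benzyloxy)-2-methoxy-6-pentadecylphenyl]ethan-1-one F7. Baeyer–Villiger oxidation (mCPBA, NaHCO3, CH2Cl2, rt), in which the only competitor of the electron-rich aryl group is a methyl group, should give the aryl acetate directly, coming back to the route at 14 and making step 9 unnecessary.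

Further compounds
F1 | step 3 | 2,2-dimethyl-6-(2-oxopropyl)-4H-1,3-dioxin-4-one | CC(=O)CC1=CC(=O)OC(C)(C)O1
F2 | step 3 | 6-(2,4-dioxononadecyl)-2,2-dimethyl-4H-1,3-dioxin-4-one | CCCCCCCCCCCCCCCC(=O)CC(=O)CC1=CC(=O)OC(C)(C)O1
F3 | step 3 | 7-hydroxy-2,2-dimethyl-5-pentadecyl-4H-1,3-benzodioxin-4-one | CCCCCCCCCCCCCCCc1cc(O)cc2OC(C)(C)OC(=O)c12
F4 | step 2 | henicosane-2,4,6-trione | CCCCCCCCCCCCCCCC(=O)CC(=O)CC(C)=O
F5 | step 2 | 3,5,7-trioxodocosanoic acid | CCCCCCCCCCCCCCCC(=O)CC(=O)CC(=O)CC(=O)O
F6 | step 8 | 1-[4-(benzyloxy)-2-methoxy-6-pentadecylphenyl]ethan-1-ol (racemic) | CCCCCCCCCCCCCCCc1cc(OCc2ccccc2)cc(OC)c1C(C)O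
F7 | step 8 | 1-[4-(benzyloxy)-2-methoxy-6-pentadecylphenyl]ethan-1-one | CCCCCCCCCCCCCCCc1cc(OCc2ccccc2)cc(OC)c1C(C)=O
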